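C2 is the quaternary carbon of the oxepine ring (O1, C2, C3, C4, C5=C6, C7). The retrosynthesis cuts, in this order: the aryl–C(=O) bond, the C2–CH2 bond of the side arm, the C2–CO2H carbon (back to a lactone carbonyl at C2), and then ring bond C3–C4 with the C5=C6 alkene returned to a vinyl group on C6.
Enabling feature: C2 carries the ring oxygen O1 and lies γ,δ to the C5=C6 alkene through C3–C4, while C6 carries C7–O1. With C2 at lactone level the ring is a 4-enolide, the product of a Claisen rearrangement of a 4-vinyl-2-methylene-1,3-dioxolane tethered through O1–C7.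
Forward: side-chain bromide → chloroketone → vinyl epoxide → five-membered vinyl carbonate (temporary ring) → methylenation and Claisen ring expansion to the seven-membered lactone (the only ring-forming event for the oxepine) → lactone carbonyl converted to C2–H/CO2H → enediolate alkylation → aryl ketone (arene brought in intact) → desilylation.
Stereochemistry: (S)-C2 comes from alkylation of a symmetric dilithium enediolate held in a mixed aggregate with a chiral lithium amide. The ring alkene geometry comes from the cyclic Claisen transition state. The side-chain (E)-alkene comes from SeO2 oxidation of the methyl group trans to the chain.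
Helpers and their removal: the carbonate/ketene acetal ring (consumed by the rearrangement), the lactone oxidation level at C2 (steps 7–9), and the silyl ethers (step 13).

Key step: step 6

Remark: compounds 1, 4, 17 and 20 are taken as purchasable. Compounds 7–10 and 13–16 are racemic by design: the stereocenter of 7–10 is erased in step 6 and C2 is set only in step 10.

Step 1
Reactants: 1 5-bromo-2-methylpent-2-ene
Product: 2 (E)-5-bromo-2-methylpent-2-en-1-ol
Conditions: SeO2 (0.3 equiv), t-BuOOH, CH2Cl2, 0 °C to rt
Reagents that add atoms: tert-butyl hydroperoxide, CC(C)(C)OO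
Why: Riley allylic oxidation (ene reaction, then [2,3]-sigmatropic shift) attacks the methyl group trans to the chain of the trisubstituted alkene, which should fix the (E)-allylic alcohol and leave the homoallylic bromide untouched.

Step 2
Reactants: 2 (E)-5-bromo-2-methylpent-2-en-1-ol
Product: 3 (E)-5-bromo-1-(tert-butyldimethylsilyloxy)-2-methylpent-2-ene
Conditions: t-BuMe2SiCl, imidazole, DMF, rt
Reagents that add atoms: tert-butyldimethylsilyl chloride, CC(C)(C)[Si](C)(C)Cl
Why: Silyl ether formation masks the primary alcohol for the organomagnesium, organotitanium and organolithium steps that follow.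

Step 3
Reactants: 3 (E)-5-bromo-1-(tert-butyldimethylsilyloxy)-2-methylpent-2-ene; 4 2-chloro-N-methoxy-N-methylacetamide
Product: 6 (E)-7-(tert-butyldimethylsilyloxy)-1-chloro-6-methylhept-5-en-2-one, via Grignard reagent 5 (not isolated)
Conditions: Mg, THF, rt; then 4, THF, −20 °C to 0 °C; 1 M HCl, 0 °C
Reagents that add atoms: magnesium, [Mg] (magnesium of 5)
Why: Grignard formation and Weinreb ketone synthesis should stop at the ketone, because the magnesium chelate of the tetrahedral adduct survives until work-up and the chloride is not displaced at low temperature.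

Step 4
Reactants: 6 (E)-7-(tert-butyldimethylsilyloxy)-1-chloro-6-methylhept-5-en-2-one
Product: 8 racemic 2-[(E)-5-(tert-butyldimethylsilyloxy)-4-methylpent-3-enyl]-2-vinyloxirane, via chlorohydrin 7 (not isolated)
Conditions: CH2=CHMgBr, THF, −78 °C; then NaOH (2 M aq.), MeOH, rt
Reagents that add atoms: vinylmagnesium bromide, C=C[Mg]Br
Why: Grignard 1,2-addition to the ketone followed by base-induced closure of the chlorohydrin (intramolecular Williamson reaction) should give the 2,2-disubstituted vinyl epoxide, whose new stereocenter is formed racemic and is erased in step 6.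

Step 5
Reactants: 8 racemic 2-[(E)-5-(tert-butyldimethylsilyloxy)-4-methylpent-3-enyl]-2-vinyloxirane
Product: 9 racemic 4-[(E)-5-(tert-butyldimethylsilyloxy)-4-methylpent-3-enyl]-4-vinyl-1,3-dioxolan-2-one
Conditions: CO2 (1 atm), Pd(PPh3)4 (5 mol %), THF, 0 °C to rt
Reagents that add atoms: carbon dioxide, O=C=O
Why: Zerovalent palladium opens the vinyl epoxide to a zwitterionic π-allyl complex whose alkoxide captures CO2 and recloses at the substituted allyl terminus (Tsuji–Trost-type CO2 insertion), which should give the five-membered carbonate with the vinyl group on the quaternary carbon.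

Step 6
Reactants: 9 racemic 4-[(E)-5-(tert-butyldimethylsilyloxy)-4-methylpent-3-enyl]-4-vinyl-1,3-dioxolan-2-one
Product: 11 6-[(E)-5-(tert-butyldimethylsilyloxy)-4-methylpent-3-enyl]-4,7-dihydrooxepin-2(3H)-one, via ketene acetal 10 (not isolated)
Conditions: Cp2TiMe2 (1.5 equiv), toluene, 105 °C, dark
Reagents that add atoms: bis(cyclopentadienyl)dimethyltitanium, C[Ti](C)(C1C=CC=C1)C1C=CC=C1
Why: On heating, Cp2TiMe2 loses methane to give Cp2Ti=CH2, which converts the carbonate C=O of 9 into the exocyclic C=CH2 of the cyclic ketene acetal 10 by [2+2] addition and cycloreversion (Petasis methylenation). Compound 10 is an O-allyl ketene acetal, and a Claisen [3,3]-sigmatropic rearrangement joins the methylene carbon to the vinyl terminus (C3–C4), breaks the allylic C6–O bond, moves the alkene to C5=C6 and turns the acetal carbon into the lactone carbonyl C2. The closest known reaction type is the tandem methylenation–Claisen ring expansion of vinyl-substituted cyclic carbonates and ketene acetals to unsaturated medium-ring lactones. The oxepinone ring is closed by a two-atom ring expansion of the 1,3-dioxolane: C3, C4 and C5 enter the ring and one oxygen leaves it as the carbonyl oxygen, through a boat-like six-membered transition state bridged by O1–C7. No stereocenter is formed: the racemic quaternary center C6 becomes trigonal, and the cis arrangement of C4 and C7 on the C5=C6 bond is enforced by the bicyclic transition state, which an open-chain Claisen rearrangement of the same tertiary allylic ether could not do. The step needs methylenation of the carbonate without consumption of the lactone that accumulates, and a [3,3] shift in preference to ionisation of the tertiary allylic C–O bond; the first is addressed by limiting the titanium reagent, the second by the two oxygen donors on the ketene acetal, which should make the concerted shift fast at the methylenation temperature.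

Step 7
Reactants: 11 6-[(E)-5-(tert-butyldimethylsilyloxy)-4-methylpent-3-enyl]-4,7-dihydrooxepin-2(3H)-one
Product: 12 6-[(E)-5-(tert-butyldimethylsilyloxy)-4-methylpent-3-enyl]-2-methylene-2,3,4,7-tetrahydrooxepine
Conditions: Cp2TiMe2 (2 equiv), toluene/THF, 65 °C, dark; base-washed glassware, used crude
Reagents that add atoms: bis(cyclopentadienyl)dimethyltitanium, C[Ti](C)(C1C=CC=C1)C1C=CC=C1
Why: A second Petasis methylenation, now of the more reactive lactone carbonyl at a temperature too low for a further sigmatropic shift, should give the exocyclic enol ether under acid-free conditions that keep the double bond exocyclic.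

Step 8
Reactants: 12 6-[(E)-5-(tert-butyldimethylsilyloxy)-4-methylpent-3-enyl]-2-methylene-2,3,4,7-tetrahydrooxepine
Product: 14 racemic {6-[(E)-5-(tert-butyldimethylsilyloxy)-4-methylpent-3-enyl]-2,3,4,7-tetrahydrooxepin-2-yl}methanol, via alkylborane 13 (not isolated)
Conditions: 9-BBN, THF, 0 °C to rt; then NaOH, H2O2, 0 °C
Reagents that add atoms: 9-borabicyclo[3.3.1]nonane, B1C2CCCC1CCC2 (boron of 13); hydrogen peroxide, OO
Why: In this hydroboration–oxidation, 9-BBN should add to the 1,1-disubstituted enol ether far faster than to either trisubstituted alkene and place boron on the terminal carbon, so oxidation gives the primary alcohol; C2 is formed racemic and is re-set in step 10.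

Step 9
Reactants: 14 racemic {6-[(E)-5-(tert-butyldimethylsilyloxy)-4-methylpent-3-enyl]-2,3,4,7-tetrahydrooxepin-2-yl}methanol
Product: 16 racemic 6-[(E)-5-(tert-butyldimethylsilyloxy)-4-methylpent-3-enyl]-2,3,4,7-tetrahydrooxepine-2-carboxylic acid, via aldehyde 15 (not isolated)
Conditions: TEMPO (0.2 equiv), PhI(OAc)2 (2.2 equiv), MeCN/H2O, rt
Reagents that add atoms: water, O
Why: Oxoammonium (TEMPO) oxidation in aqueous acetonitrile should take the primary alcohol through the aldehyde hydrate to the acid without touching the alkenes or the silyl ether.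

Step 10
Reactants: 16 racemic 6-[(E)-5-(tert-butyldimethylsilyloxy)-4-methylpent-3-enyl]-2,3,4,7-tetrahydrooxepine-2-carboxylic acid; 17 2-bromo-N-methoxy-N-methylacetamide
Product: 19 (S)-6-[(E)-5-(tert-butyldimethylsilyloxy)-4-methylpent-3-enyl]-2-{2-[methoxy(methyl)amino]-2-oxoethyl}-2,3,4,7-tetrahydrooxepine-2-carboxylic acid, via dilithium enediolate 18 (not isolated)
Conditions: (R,R)-N,N′-bis(1-phenyl-2-piperidin-1-ylethyl)propane-1,3-diamine (1.05 equiv), n-BuLi (4 equiv), THF, 0 °C; then 17, −78 °C; dilute HCl work-up (amine recovered by extraction)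
Reagents that add atoms: n-butyllithium, [Li]CCCC (lithium of 18)
Why: Proposed new method: the dilithiated C2-symmetric tetramine deprotonates 16 twice to the dilithium enediolate 18, which has no E/Z isomers because both enolate oxygens carry lithium, and holds it in a mixed aggregate in which ring oxygen O1 is bound to lithium so that the two faces of C2 (ring-oxygen side versus ring-CH2 side) sit differently against the chiral amide; the SN2-activated α-bromo amide 17 should then enter from the open face to set (S)-C2 (sense assigned by analogy, the antipodal amine being available), the closest known reaction type being the enantioselective alkylation of α-alkoxy-α-arylacetic acid enediolates to tetrasubstituted centers under the same lithium amide control.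

Step 11
Reactants: 20 2-bromobenzene-1,4-diol
Product: 21 2-bromo-1,4-bis(tert-butyldimethylsilyloxy)benzene
Conditions: t-BuMe2SiCl (2.2 equiv), imidazole, DMF, rt
Reagents that add atoms: tert-butyldimethylsilyl chloride, CC(C)(C)[Si](C)(C)Cl
Why: Silyl ether formation on both phenols gives an aryl bromide fit for halogen–lithium exchange, with protecting groups that leave in the final fluoride step.

Step 12
Reactants: 19 (S)-6-[(E)-5-(tert-butyldimethylsilyloxy)-4-methylpent-3-enyl]-2-{2-[methoxy(methyl)amino]-2-oxoethyl}-2,3,4,7-tetrahydrooxepine-2-carboxylic acid; 21 2-bromo-1,4-bis(tert-butyldimethylsilyloxy)benzene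
Product: 23 (S)-2-{2-[2,5-bis(tert-butyldimethylsilyloxy)phenyl]-2-oxoethyl}-6-[(E)-5-(tert-butyldimethylsilyloxy)-4-methylpent-3-enyl]-2,3,4,7-tetrahydrooxepine-2-carboxylic acid, via aryllithium 22 (not isolated)
Conditions: 21 (2.4 equiv), n-BuLi, THF, −78 °C; then 19, −78 °C; dilute HCl, 0 °C
Reagents that add atoms: n-butyllithium, [Li]CCCC (lithium of 22)
Why: Bromine–lithium exchange and Weinreb ketone synthesis should give the aryl ketone, since the first equivalent of aryllithium turns the acid into its unreactive lithium carboxylate, the chelated tetrahedral adduct prevents over-addition, and C2, having no hydrogen, cannot epimerise.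

Step 13
Reactants: 23 (S)-2-{2-[2,5-bis(tert-butyldimethylsilyloxy)phenyl]-2-oxoethyl}-6-[(E)-5-(tert-butyldimethylsilyloxy)-4-methylpent-3-enyl]-2,3,4,7-tetrahydrooxepine-2-carboxylic acid
Product: 24 (S)-2-[2-(2,5-dihydroxyphenyl)-2-oxoethyl]-6-[(E)-5-hydroxy-4-methylpent-3-enyl]-2,3,4,7-tetrahydrooxepine-2-carboxylic acid
Conditions: Bu4NF (4 equiv), AcOH (4 equiv), degassed THF, 0 °C to rt, under argon
Reagents that add atoms: none
Why: Fluoride-mediated desilylation buffered with acetic acid should remove the three silyl ethers near neutral pH, which avoids base-induced β-elimination (retro-oxa-Michael opening) of the β-alkoxy ketone and air oxidation of the hydroquinone, and leaves C2 untouched.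

Compound list
1 | 5-bromo-2-methylpent-2-ene | CC(C)=CCCBr | starting material
2 | (E)-5-bromo-2-methylpent-2-en-1-ol | C/C(=C\CCBr)CO | intermediate
3 | (E)-5-bromo-1-(tert-butyldimethylsilyloxy)-2-methylpent-2-ene | C/C(=C\CCBr)CO[Si](C)(C)C(C)(C)C | intermediate
4 | 2-chloro-N-methoxy-N-methylacetamide | CON(C)C(=O)CCl | starting material
5 | (E)-[5-(tert-butyldimethylsilyloxy)-4-methylpent-3-enyl]magnesium bromide | C/C(=C\CC[Mg]Br)CO[Si](C)(C)C(C)(C)C | intermediate
6 | (E)-7-(tert-butyldimethylsilyloxy)-1-chloro-6-methylhept-5-en-2-one | C/C(=C\CCC(=O)CCl)CO[Si](C)(C)C(C)(C)C | intermediate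
7 | racemic (E)-8-(tert-butyldimethylsilyloxy)-3-(chloromethyl)-7-methylocta-1,6-dien-3-ol | C/C(=C\CCC(O)(CCl)C=C)CO[Si](C)(C)C(C)(C)C | intermediate
8 | racemic 2-[(E)-5-(tert-butyldimethylsilyloxy)-4-methylpent-3-enyl]-2-vinyloxirane | C/C(=C\CCC1(C=C)CO1)CO[Si](C)(C)C(C)(C)C | intermediate
9 | racemic 4-[(E)-5-(tert-butyldimethylsilyloxy)-4-methylpent-3-enyl]-4-vinyl-1,3-dioxolan-2-one | C/C(=C\CCC1(C=C)COC(=O)O1)CO[Si](C)(C)C(C)(C)C | intermediate
10 | racemic 4-[(E)-5-(tert-butyldimethylsilyloxy)-4-methylpent-3-enyl]-2-methylene-4-vinyl-1,3-dioxolane | C/C(=C\CCC1(C=C)COC(=C)O1)CO[Si](C)(C)C(C)(C)C | intermediate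
11 | 6-[(E)-5-(tert-butyldimethylsilyloxy)-4-methylpent-3-enyl]-4,7-dihydrooxepin-2(3H)-one | C/C(=C\CCC1=CCCC(=O)OC1)CO[Si](C)(C)C(C)(C)C | intermediate
12 | 6-[(E)-5-(tert-butyldimethylsilyloxy)-4-methylpent-3-enyl]-2-methylene-2,3,4,7-tetrahydrooxepine | C/C(=C\CCC1=CCCC(=C)OC1)CO[Si](C)(C)C(C)(C)C | intermediate
13 | racemic 9-({6-[(E)-5-(tert-butyldimethylsilyloxy)-4-methylpent-3-enyl]-2,3,4,7-tetrahydrooxepin-2-yl}methyl)-9-borabicyclo[3.3.1]nonane | C/C(=C\CCC1=CCCC(CB2C3CCCC2CCC3)OC1)CO[Si](C)(C)C(C)(C)C | intermediate
14 | racemic {6-[(E)-5-(tert-butyldimethylsilyloxy)-4-methylpent-3-enyl]-2,3,4,7-tetrahydrooxepin-2-yl}methanol | C/C(=C\CCC1=CCCC(CO)OC1)CO[Si](C)(C)C(C)(C)C | intermediate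
15 | racemic 6-[(E)-5-(tert-butyldimethylsilyloxy)-4-methylpent-3-enyl]-2,3,4,7-tetrahydrooxepine-2-carbaldehyde | C/C(=C\CCC1=CCCC(C=O)OC1)CO[Si](C)(C)C(C)(C)C | intermediate
16 | racemic 6-[(E)-5-(tert-butyldimethylsilyloxy)-4-methylpent-3-enyl]-2,3,4,7-tetrahydrooxepine-2-carboxylic acid | C/C(=C\CCC1=CCCC(C(=O)O)OC1)CO[Si](C)(C)C(C)(C)C | intermediate
17 | 2-bromo-N-methoxy-N-methylacetamide | CON(C)C(=O)CBr | starting material
18 | dilithium enediolate of acid 16 | C/C(=C\CCC1=CCCC(=C([O-])[O-])OC1)CO[Si](C)(C)C(C)(C)C.[Li+].[Li+] | intermediate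
19 | (S)-6-[(E)-5-(tert-butyldimethylsilyloxy)-4-methylpent-3-enyl]-2-{2-[methoxy(methyl)amino]-2-oxoethyl}-2,3,4,7-tetrahydrooxepine-2-carboxylic acid | C/C(=C\CCC1=CCC[C@](CC(=O)N(C)OC)(C(=O)O)OC1)CO[Si](C)(C)C(C)(C)C | intermediate
20 | 2-bromobenzene-1,4-diol | Oc1ccc(O)c(Br)c1 | starting material
21 | 2-bromo-1,4-bis(tert-butyldimethylsilyloxy)benzene | CC(C)(C)[Si](C)(C)Oc1ccc(O[Si](C)(C)C(C)(C)C)c(Br)c1 | intermediate
22 | [2,5-bis(tert-butyldimethylsilyloxy)phenyl]lithium | CC(C)(C)[Si](C)(C)Oc1ccc(O[Si](C)(C)C(C)(C)C)c([Li])c1 | intermediate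
23 | (S)-2-{2-[2,5-bis(tert-butyldimethylsilyloxy)phenyl]-2-oxoethyl}-6-[(E)-5-(tert-butyldimethylsilyloxy)-4-methylpent-3-enyl]-2,3,4,7-tetrahydrooxepine-2-carboxylic acid | C/C(=C\CCC1=CCC[C@](CC(=O)c2cc(O[Si](C)(C)C(C)(C)C)ccc2O[Si](C)(C)C(C)(C)C)(C(=O)O)OC1)CO[Si](C)(C)C(C)(C)C | intermediate
24 | (S)-2-[2-(2,5-dihydroxyphenyl)-2-oxoethyl]-6-[(E)-5-hydroxy-4-methylpent-3-enyl]-2,3,4,7-tetrahydrooxepine-2-carboxylic acid | C/C(=C\CCC1=CCC[C@](CC(=O)c2cc(O)ccc2O)(C(=O)O)OC1)CO | target

Total steps: 13. Longest linear sequence: 12 steps (steps 1 to 10, then 12 and 13; step 11 is a one-step side branch).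

Steps most likely to fail

Step 10 (proposed new method). What may go wrong: insufficient facial discrimination of the enediolate in the mixed aggregate, or proton transfer from the α-bromo amide to the enediolate in place of alkylation. The fallback uses known chemistry, sets out from 16 and comes back at 19. Double deprotonation of 16 with LiN(i-Pr)2 (2.2 equiv, THF, 0 °C) and alkylation with 17 at −78 °C would give the racemic 2-{2-[methoxy(methyl)amino]-2-oxoethyl} acid F1. Classical resolution follows: salt formation with (S)-1-phenylethylamine and fractional crystallisation would separate the salt of the (S)-acid F2 from the salt of the (R)-acid F3, the antipodal amine being used if the salt of the (R)-acid proves the less soluble one. Dilute HCl then liberates 19.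

Step 6 (key step). What may go wrong: methylenation of the lactone as fast as it forms, followed at 105 °C by a second [3,3] shift of the resulting allyl vinyl ether with ring contraction; or thermal loss of the titanium reagent before the less electrophilic carbonate has reacted. The fallback sets out from 9 and comes back at 11, and generates the same ketene acetal with no olefinating reagent present. Methanolysis of 9 (K2CO3, MeOH) would give the diol F4. Acetal exchange with (phenylselanyl)acetaldehyde diethyl acetal (pyridinium p-toluenesulfonate, toluene, heat) would give the 2-(phenylselanylmethyl)-1,3-dioxolane F5. Oxidation with NaIO4 would give the selenoxide F6, and syn-elimination in refluxing xylene with DBU would release ketene acetal 10, which rearranges to 11 as in the main route.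

Step 12. What may go wrong: migration of silicon from oxygen to the lithiated ortho carbon (retro-Brook shift) before acylation, incomplete bromine–lithium exchange, or enolisation of the amide by the aryllithium. The fallback sets out from 19 and comes back at 24, bypassing 23, with an aryl nucleophile that cannot undergo silyl migration. 1,4-Bis(methoxymethoxy)benzene would be lithiated next to an acetal oxygen (n-BuLi, THF, 0 °C, directed ortho metalation) to give [2,5-bis(methoxymethoxy)phenyl]lithium F7. Addition of F7 to 19 at −78 °C would give the acetal-protected keto acid F8. HCl in aqueous methanol would then remove both methoxymethyl ethers and the silyl ether in one operation to give 24.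

Further compounds
F1 | step 10 | racemic 6-[(E)-5-(tert-butyldimethylsilyloxy)-4-methylpent-3-enyl]-2-{2-[methoxy(methyl)amino]-2-oxoethyl}-2,3,4,7-tetrahydrooxepine-2-carboxylic acid | C/C(=C\CCC1=CCCC(CC(=O)N(C)OC)(C(=O)O)OC1)CO[Si](C)(C)C(C)(C)C
F2 | step 10 | (S)-1-phenylethylammonium salt of the (S)-acid 19 | C/C(=C\CCC1=CCC[C@](CC(=O)N(C)OC)(C(=O)[O-])OC1)CO[Si](C)(C)C(C)(C)C.C[C@H]([NH3+])c1ccccc1
F3 | step 10 | (S)-1-phenylethylammonium salt of the (R)-acid | C/C(=C\CCC1=CCC[C@@](CC(=O)N(C)OC)(C(=O)[O-])OC1)CO[Si](C)(C)C(C)(C)C.C[C@H]([NH3+])c1ccccc1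
F4 | step 6 | racemic (E)-7-(tert-butyldimethylsilyloxy)-6-methyl-2-vinylhept-5-ene-1,2-diol | C/C(=C\CCC(O)(CO)C=C)CO[Si](C)(C)C(C)(C)C
F5 | step 6 | 4-[(E)-5-(tert-butyldimethylsilyloxy)-4-methylpent-3-enyl]-2-(phenylselanylmethyl)-4-vinyl-1,3-dioxolane | C/C(=C\CCC1(C=C)COC(C[Se]c2ccccc2)O1)CO[Si](C)(C)C(C)(C)C
F6 | step 6 | 4-[(E)-5-(tert-butyldimethylsilyloxy)-4-methylpent-3-enyl]-2-(phenylseleninylmethyl)-4-vinyl-1,3-dioxolane | C/C(=C\CCC1(C=C)COC(C[Se](=O)c2ccccc2)O1)CO[Si](C)(C)C(C)(C)C
F7 | step 12 | [2,5-bis(methoxymethoxy)phenyl]lithium | COCOc1ccc(OCOC)c([Li])c1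
F8 | step 12 | (S)-2-{2-[2,5-bis(methoxymethoxy)phenyl]-2-oxoethyl}-6-[(E)-5-(tert-butyldimethylsilyloxy)-4-methylpent-3-enyl]-2,3,4,7-tetrahydrooxepine-2-carboxylic acid | C/C(=C\CCC1=CCC[C@](CC(=O)c2cc(OCOC)ccc2OCOC)(C(=O)O)OC1)CO[Si](C)(C)C(C)(C)C
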